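**Retrosynthetic overview**

1. Target 18 is guibourtinidol-(4α→6)-fisetinidol (upper unit 2R,3S,4R, all-trans; lower unit 2R,3S); it comes from the penta-O-benzyl ether 17 by hydrogenolysis.
2. The C4–C6 bond of 17 comes from anti opening of the upper flav-3-ene 3β,4β-epoxide 16 at C-4 by C-6 of tri-O-benzylfisetinidol 15; this sets C-3 and C-4 of the upper unit from C-2.
3. 15 comes from the lower flav-3-ene 13 by hydroboration–oxidation; flav-3-enes 7 and 13 come from cis-flavan-4-ols 5 and 11 by dehydration.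
4. Ring formation: pyran ring C (upper) and pyran ring F (lower) are each closed first, by chalcone-isomerase-type oxa-Michael cyclisation of 2'-hydroxychalcones 3 and 9, run reversibly under asymmetric transfer hydrogenation so each ring is drained to one enantiomer. The four benzene rings (A, B, D, E) are bought.
5. Chalcones 3 and 9 come from acetophenone 1 and aldehydes 2 and 8 (Claisen–Schmidt).

Assumption: the benzyl ethers 1, 2 and 8 are taken as inexpensive catalogue starting materials; TsDPEN = N-tosyl-1,2-diphenylethylenediamine.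

**Route**

Step 1
Reactants: 1 1-[4-(benzyloxy)-2-hydroxyphenyl]ethan-1-one; 2 4-(benzyloxy)benzaldehyde
Product: 3 (E)-1-[4-(benzyloxy)-2-hydroxyphenyl]-3-[4-(benzyloxy)phenyl]prop-2-en-1-one
Conditions: KOH (5 equiv), EtOH/THF, rt to 40 °C, 24 h; then 1 M HCl
Reagents that add atoms: none
Why: Claisen–Schmidt (crossed aldol) condensation of a methyl ketone with a non-enolisable aldehyde gives the thermodynamic E-enone, and no stereocentre is formed.

Step 2
Reactants: 3 (E)-1-[4-(benzyloxy)-2-hydroxyphenyl]-3-[4-(benzyloxy)phenyl]prop-2-en-1-one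
Product: 5 (2S,4S)-7-(benzyloxy)-2-[4-(benzyloxy)phenyl]chroman-4-ol, via racemic flavanone 4 (not isolated)
Conditions: DBU (4 equiv), MeCN, 40 °C, 2 h; then HCO2H (3 equiv), RuCl[(S,S)-TsDPEN](p-cymene) (2 mol %), 40 °C, 24–48 h
Reagents that add atoms: none
Why: Proposed new method: the amine base keeps chalcone 3 and racemic flavanone 4 in oxa-Michael/retro-oxa-Michael equilibrium (the non-enzymatic chalcone isomerase reaction) while the (S,S)-ruthenium hydride reduces only the matched (2S)-flavanone to the 2,4-cis (4S) alcohol, so ring C is closed and C-2 is set by dynamic kinetic resolution; the closest known reaction types are Noyori–Ikariya asymmetric transfer hydrogenation with dynamic kinetic resolution of base-racemising ketones and the kinetic resolution of flavanones by the same catalysts.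

Step 3
Reactants: 5 (2S,4S)-7-(benzyloxy)-2-[4-(benzyloxy)phenyl]chroman-4-ol
Product: 7 (2S)-7-(benzyloxy)-2-[4-(benzyloxy)phenyl]-2H-chromene, via 4-mesylate 6 (not isolated)
Conditions: MsCl (1.5 equiv), Et3N (5 equiv), CH2Cl2, 0 °C to 40 °C, dark
Reagents that add atoms: none
Why: Mesylation followed by E1-type elimination of the p-alkoxybenzylic sulfonate gives the conjugated C3=C4 alkene whatever the C-4 configuration, and because the medium stays basic the acid-labile C-2 ether is not ionised, so the (2S) centre from step 2 is carried through.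

Step 4
Reactants: 1 1-[4-(benzyloxy)-2-hydroxyphenyl]ethan-1-one; 8 3,4-bis(benzyloxy)benzaldehyde
Product: 9 (E)-1-[4-(benzyloxy)-2-hydroxyphenyl]-3-[3,4-bis(benzyloxy)phenyl]prop-2-en-1-one
Conditions: KOH (5 equiv), EtOH/THF, rt to 40 °C, 24 h; then 1 M HCl
Reagents that add atoms: none
Why: Claisen–Schmidt condensation as in step 1 gives the E-chalcone, and no stereocentre is formed.

Step 5
Reactants: 9 (E)-1-[4-(benzyloxy)-2-hydroxyphenyl]-3-[3,4-bis(benzyloxy)phenyl]prop-2-en-1-one
Product: 11 (2S,4S)-7-(benzyloxy)-2-[3,4-bis(benzyloxy)phenyl]chroman-4-ol, via racemic flavanone 10 (not isolated)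
Conditions: DBU (4 equiv), MeCN, 40 °C, 2 h; then HCO2H (3 equiv), RuCl[(S,S)-TsDPEN](p-cymene) (2 mol %), 40 °C, 24–48 h
Reagents that add atoms: none
Why: Proposed new method: as in step 2, reversible base-mediated oxa-Michael closure of ring F gives racemising flavanone 10, from which the (S,S)-ruthenium hydride removes only the (2S)-enantiomer as the 2,4-cis (4S) alcohol, so C-2 of the lower unit is set by dynamic kinetic resolution; the closest known reaction type is Noyori–Ikariya asymmetric transfer hydrogenation with dynamic kinetic resolution.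

Step 6
Reactants: 11 (2S,4S)-7-(benzyloxy)-2-[3,4-bis(benzyloxy)phenyl]chroman-4-ol
Product: 13 (2S)-7-(benzyloxy)-2-[3,4-bis(benzyloxy)phenyl]-2H-chromene, via 4-mesylate 12 (not isolated)
Conditions: MsCl (1.5 equiv), Et3N (5 equiv), CH2Cl2, 0 °C to 40 °C, dark
Reagents that add atoms: none
Why: Mesylation and E1-type elimination under basic conditions as in step 3 give the flav-3-ene without touching C-2.

Step 7
Reactants: 13 (2S)-7-(benzyloxy)-2-[3,4-bis(benzyloxy)phenyl]-2H-chromene
Product: 15 (2R,3S)-7-(benzyloxy)-2-[3,4-bis(benzyloxy)phenyl]chroman-3-ol, via 3-boryl flavan 14 (not isolated)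
Conditions: BH3·THF (2 equiv), THF, 0 °C to rt; then 3 M NaOH, 30% H2O2, 0 °C to rt
Reagents that add atoms: hydrogen peroxide, OO
Why: Brown hydroboration–oxidation puts boron on C-3 (away from the benzylic C-4, which is further polarised by the para 7-benzyloxy group) by syn addition to the face opposite the 2-aryl group, and oxidation with retention gives the 2,3-trans alcohol (the change of the C-2 descriptor from S to R is only a change of CIP priorities).

Step 8
Reactants: 7 (2S)-7-(benzyloxy)-2-[4-(benzyloxy)phenyl]-2H-chromene; 15 (2R,3S)-7-(benzyloxy)-2-[3,4-bis(benzyloxy)phenyl]chroman-3-ol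
Product: 17 (2R,3S,4S)-7-(benzyloxy)-2-[4-(benzyloxy)phenyl]-4-{(2R,3S)-7-(benzyloxy)-2-[3,4-bis(benzyloxy)phenyl]-3-hydroxychroman-6-yl}chroman-3-ol, via upper-unit epoxide 16 (not isolated)
Conditions: DMDO (1.2 equiv, dried acetone solution), CH2Cl2, −40 to 0 °C; volatiles removed at 0 °C; then 15 (3 equiv, excess recovered), BF3·OEt2 (0.2 equiv), CH2Cl2, −78 to −40 °C
Reagents that add atoms: dimethyldioxirane, CC1(C)OO1
Why: DMDO epoxidation occurs on the face opposite the 2-aryl group, and Friedel–Crafts opening of the benzylic, p-alkoxy-stabilised C-4 position by C-6 of 15 (para to O-1, ortho to the benzyloxy group, less hindered than C-8) occurs with inversion, which gives the 3,4-trans (4α) aryl group and the free 3β-hydroxyl.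

Step 9
Reactants: 17 (2R,3S,4S)-7-(benzyloxy)-2-[4-(benzyloxy)phenyl]-4-{(2R,3S)-7-(benzyloxy)-2-[3,4-bis(benzyloxy)phenyl]-3-hydroxychroman-6-yl}chroman-3-ol
Product: 18 (2R,3S,4R)-4-[(2R,3S)-2-(3,4-dihydroxyphenyl)-3,7-dihydroxychroman-6-yl]-2-(4-hydroxyphenyl)chroman-3,7-diol
Conditions: H2 (1 atm), Pd(OH)2/C (20 wt %), THF/MeOH 1:1, rt; filtered under argon
Reagents that add atoms: none
Why: Catalytic hydrogenolysis cleaves the five benzyl aryl ethers while the diarylmethine C4–C6 bond, the cyclic benzylic ethers and all five stereocentres are untouched (the C-4 descriptor changes from S to R only because the CIP priorities change on debenzylation).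

**Compound list**

1 | 1-[4-(benzyloxy)-2-hydroxyphenyl]ethan-1-one | CC(=O)c1ccc(OCc2ccccc2)cc1O | starting material
2 | 4-(benzyloxy)benzaldehyde | O=Cc1ccc(OCc2ccccc2)cc1 | starting material
3 | (E)-1-[4-(benzyloxy)-2-hydroxyphenyl]-3-[4-(benzyloxy)phenyl]prop-2-en-1-one | O=C(/C=C/c1ccc(OCc2ccccc2)cc1)c1ccc(OCc2ccccc2)cc1O | intermediate
4 | racemic 7-(benzyloxy)-2-[4-(benzyloxy)phenyl]chroman-4-one (not isolated) | O=C1CC(c2ccc(OCc3ccccc3)cc2)Oc2cc(OCc3ccccc3)ccc21 | intermediate
5 | (2S,4S)-7-(benzyloxy)-2-[4-(benzyloxy)phenyl]chroman-4-ol (2,4-cis) | O[C@H]1C[C@@H](c2ccc(OCc3ccccc3)cc2)Oc2cc(OCc3ccccc3)ccc21 | intermediate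
6 | (2S,4S)-7-(benzyloxy)-2-[4-(benzyloxy)phenyl]chroman-4-yl methanesulfonate (not isolated) | CS(=O)(=O)O[C@H]1C[C@@H](c2ccc(OCc3ccccc3)cc2)Oc2cc(OCc3ccccc3)ccc21 | intermediate
7 | (2S)-7-(benzyloxy)-2-[4-(benzyloxy)phenyl]-2H-chromene | C1=C[C@@H](c2ccc(OCc3ccccc3)cc2)Oc2cc(OCc3ccccc3)ccc21 | intermediate
8 | 3,4-bis(benzyloxy)benzaldehyde | O=Cc1ccc(OCc2ccccc2)c(OCc2ccccc2)c1 | starting material
9 | (E)-1-[4-(benzyloxy)-2-hydroxyphenyl]-3-[3,4-bis(benzyloxy)phenyl]prop-2-en-1-one | O=C(/C=C/c1ccc(OCc2ccccc2)c(OCc2ccccc2)c1)c1ccc(OCc2ccccc2)cc1O | intermediate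
10 | racemic 7-(benzyloxy)-2-[3,4-bis(benzyloxy)phenyl]chroman-4-one (not isolated) | O=C1CC(c2ccc(OCc3ccccc3)c(OCc3ccccc3)c2)Oc2cc(OCc3ccccc3)ccc21 | intermediate
11 | (2S,4S)-7-(benzyloxy)-2-[3,4-bis(benzyloxy)phenyl]chroman-4-ol (2,4-cis) | O[C@H]1C[C@@H](c2ccc(OCc3ccccc3)c(OCc3ccccc3)c2)Oc2cc(OCc3ccccc3)ccc21 | intermediate
12 | (2S,4S)-7-(benzyloxy)-2-[3,4-bis(benzyloxy)phenyl]chroman-4-yl methanesulfonate (not isolated) | CS(=O)(=O)O[C@H]1C[C@@H](c2ccc(OCc3ccccc3)c(OCc3ccccc3)c2)Oc2cc(OCc3ccccc3)ccc21 | intermediate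
13 | (2S)-7-(benzyloxy)-2-[3,4-bis(benzyloxy)phenyl]-2H-chromene | C1=C[C@@H](c2ccc(OCc3ccccc3)c(OCc3ccccc3)c2)Oc2cc(OCc3ccccc3)ccc21 | intermediate
14 | [(2S,3S)-7-(benzyloxy)-2-[3,4-bis(benzyloxy)phenyl]chroman-3-yl]borane, boron trans to the 2-aryl group (not isolated) | B[C@H]1Cc2ccc(OCc3ccccc3)cc2O[C@@H]1c1ccc(OCc2ccccc2)c(OCc2ccccc2)c1 | intermediate
15 | (2R,3S)-7-(benzyloxy)-2-[3,4-bis(benzyloxy)phenyl]chroman-3-ol (7,3',4'-tri-O-benzylfisetinidol) | O[C@H]1Cc2ccc(OCc3ccccc3)cc2O[C@@H]1c1ccc(OCc2ccccc2)c(OCc2ccccc2)c1 | intermediate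
16 | (2R,3S,4S)-7-(benzyloxy)-2-[4-(benzyloxy)phenyl]-3,4-epoxychroman, oxirane trans to the 2-aryl group (not isolated) | [C@H]1(c2ccc(OCc3ccccc3)cc2)Oc2cc(OCc3ccccc3)ccc2[C@@H]2O[C@H]12 | intermediate
17 | (2R,3S,4S)-7-(benzyloxy)-2-[4-(benzyloxy)phenyl]-4-{(2R,3S)-7-(benzyloxy)-2-[3,4-bis(benzyloxy)phenyl]-3-hydroxychroman-6-yl}chroman-3-ol (penta-O-benzyl guibourtinidol-(4α→6)-fisetinidol, all-trans) | C(c1ccccc1)Oc1ccc([C@H]2Oc3cc(OCc4ccccc4)ccc3[C@@H](c3cc4c(cc3OCc3ccccc3)O[C@H](c3ccc(OCc5ccccc5)c(OCc5ccccc5)c3)[C@@H](O)C4)[C@@H]2O)cc1 | intermediate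
18 | (2R,3S,4R)-4-[(2R,3S)-2-(3,4-dihydroxyphenyl)-3,7-dihydroxychroman-6-yl]-2-(4-hydroxyphenyl)chroman-3,7-diol (guibourtinidol-(4α→6)-fisetinidol) | Oc1ccc([C@H]2Oc3cc(O)ccc3[C@@H](c3cc4c(cc3O)O[C@H](c3ccc(O)c(O)c3)[C@@H](O)C4)[C@@H]2O)cc1 | target

**Step count and risks**

Total: 9 steps. Longest linear sequence: 6 steps (steps 4, 5, 6, 7, 8, 9).

The three steps most likely to fail:

Step 2. The ruthenium hydride may reduce the enone C=C of chalcone 3 to a dihydrochalcone, or ring opening of the mismatched flavanone may be too slow, leaving only a kinetic resolution. The fallback sets out from chalcone 3 and comes back at flavene 7, so step 3 is bypassed as well. Luche 1,2-reduction (NaBH4, CeCl3·7H2O, MeOH/THF, −20 °C) gives racemic (E)-1-[4-(benzyloxy)-2-hydroxyphenyl]-3-[4-(benzyloxy)phenyl]prop-2-en-1-ol F1. F1 is ionised by a chiral BINOL-derived N-triflylphosphoramide (5 mol %, toluene, −40 °C) to an achiral allyl cation/o-quinone methide held as a contact ion pair with the chiral anion. Enantioselective C–O ring closure then gives (2S)-7; the catalyst antipode is chosen to give S. The stereocentre then comes from asymmetric ion-pair catalysis, not from a reduction.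

Step 5. This carries the same risk as step 2, on the lower half. The fallback sets out from chalcone 9 and comes back at 11. Chalcone 9 is cyclised completely to racemic flavanone 10 (NaOAc, EtOH, reflux), which is isolated by crystallisation. 10 is then resolved by classical kinetic resolution under non-racemising acidic transfer hydrogenation (RuCl[(S,S)-TsDPEN](p-cymene), HCO2H/Et3N 5:2, EtOAc, rt), stopped near 50% conversion. This gives 11 and unreacted (2R)-7-(benzyloxy)-2-[3,4-bis(benzyloxy)phenyl]chroman-4-one F2. F2 is separated, racemised back to 10 with DBU in a separate flask and recycled. Reduction and racemisation are decoupled, so the open chalcone never meets the hydride catalyst.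

Step 8. Epoxide 16 is very labile: it can rearrange to the flavan-3-one or self-condense, and an ionised C-4 could also give some 3,4-cis or C-8-linked product. The fallback sets out from flavene 7 and comes back at 17. Dihydroxylation (OsO4 cat., N-methylmorpholine N-oxide, acetone/H2O, 0 °C) on the face opposite the 2-aryl group gives the stable, isolable (2R,3S,4S)-7-(benzyloxy)-2-[4-(benzyloxy)phenyl]chroman-3,4-diol F3 (2,3-trans-3,4-cis, the O-benzylated leucoguibourtinidin). F3 is condensed with 15 (3 equiv) under BF3·OEt2 in CH2Cl2 at −78 °C through the C-4 benzylic carbocation (flavan-3,4-diol/flavan-3-ol condensation). The nucleophile adds preferentially trans to the 3-hydroxyl, and the minor 3,4-cis isomer is removed by chromatography of 17.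

**Further compounds**

F1 | step 2 | racemic (E)-1-[4-(benzyloxy)-2-hydroxyphenyl]-3-[4-(benzyloxy)phenyl]prop-2-en-1-ol | OC(/C=C/c1ccc(OCc2ccccc2)cc1)c1ccc(OCc2ccccc2)cc1O
F2 | step 5 | (2R)-7-(benzyloxy)-2-[3,4-bis(benzyloxy)phenyl]chroman-4-one | O=C1C[C@H](c2ccc(OCc3ccccc3)c(OCc3ccccc3)c2)Oc2cc(OCc3ccccc3)ccc21
F3 | step 8 | (2R,3S,4S)-7-(benzyloxy)-2-[4-(benzyloxy)phenyl]chroman-3,4-diol | O[C@@H]1[C@H](O)[C@@H](c2ccc(OCc3ccccc3)cc2)Oc2cc(OCc3ccccc3)ccc21
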